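**Plan**

1. Retrosynthetic cuts, in order: C1–OH back to the C1 ketone; the ten-membered ring at C3–C4; the side arm at C8–C9; the butenolide at C7–C8 (a vinyl group), C11–C13, O–C12 and C6–C7.
2. Forward: the butenolide ring (O, C6, C7, C11, C12) is made first from (Z)-3-iodobut-2-enal, methyl propiolate, a vinyl Grignard reagent and formaldehyde, and its C7 vinyl group is cut down to the C8 aldehyde.
3. An allylboronate carrying C9, C10, C14 and the cyclopropanol carbons C1–C3 is joined at C8–C9, and the ten-membered carbocycle closes last at C3–C4.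
4. Enabling feature: in the ten-membered ring the plain C2H2–C3H2 pair sits between oxygen-bearing C1 and C4 of the cis C4=C5 alkene, so C1–C3 can be carried as a strained cyclopropanol whose opening on palladium hands C3 to an alkenyl iodide at C4.
5. Stereochemistry: C6 from a zinc–ProPhenol alkynylation, C8 from a chiral phosphoric acid allylboration, C1 from a Corey–Bakshi–Shibata reduction; the 4Z alkene from trans-hydroalumination/iodination of but-2-yn-1-ol, kept by a stereoretentive coupling.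

Key step: step 16

Assumption: (S,S)-ProPhenol is taken to give the 4R carbinol 5 and (S)-TRIP the 8S carbinol 21, by analogy with enal and aryl aldehyde cases; if either sense proved opposite, the antipodal catalyst would be used with no other change.

**Route**

Step 1
Reactants: 1 but-2-yn-1-ol
Product: 2 (Z)-3-iodobut-2-en-1-ol
Conditions: NaAlH2(OCH2CH2OMe)2 (Red-Al), THF, 0 °C → rt; then I2, −78 → 0 °C
Reagents that add atoms: iodine, I-I
Why: Hydroxyl-directed trans-hydroalumination puts aluminium on C3 cis to the carbinol carbon, and iodinolysis with retention should fix the Z iodoalkene that becomes C4=C5.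

Step 2
Reactants: 2 (Z)-3-iodobut-2-en-1-ol
Product: 3 (Z)-3-iodobut-2-enal
Conditions: MnO2, CH2Cl2, rt
Reagents that add atoms: none
Why: Neutral allylic oxidation with MnO2 should give the sensitive Z enal without isomerisation; it is used at once.

Step 3
Reactants: 3 (Z)-3-iodobut-2-enal; 4 methyl propiolate
Product: 5 methyl (4R,5Z)-4-hydroxy-6-iodohept-5-en-2-ynoate
Conditions: Me2Zn, (S,S)-ProPhenol (20 mol %), Ph3PO (40 mol %), toluene, 0 °C
Reagents that add atoms: none
Why: The dinuclear zinc–ProPhenol catalysed alkynylation of enals with propiolate should set C6 (C4 of 5, R) under catalyst control.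

Step 4
Reactants: 5 methyl (4R,5Z)-4-hydroxy-6-iodohept-5-en-2-ynoate
Product: 6 methyl (4R,5Z)-6-iodo-4-[(triethylsilyl)oxy]hept-5-en-2-ynoate
Conditions: TESCl, imidazole, CH2Cl2, 0 °C
Reagents that add atoms: triethylsilyl chloride, CC[Si](Cl)(CC)CC
Why: Silylation of the propargylic alcohol keeps the alkoxide out of the copper step, so that the addition to the ynoate runs syn and the oxygen is freed only when lactonisation is wanted.

Step 5
Reactants: 6 methyl (4R,5Z)-6-iodo-4-[(triethylsilyl)oxy]hept-5-en-2-ynoate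
Product: 9 (5R)-3-(hydroxymethyl)-5-[(1Z)-2-iodoprop-1-en-1-yl]-4-vinylfuran-2(5H)-one, via aldol adduct 7 (not isolated), via desilylated hydroxy ester 8 (not isolated)
Conditions: vinylMgBr, CuI (10 mol %), LiCl, THF, −78 °C; CH2O (gas from paraformaldehyde), −78 → −40 °C; then 1 M HCl, THF, rt
Reagents that add atoms: vinylmagnesium bromide, C=C[Mg]Br; formaldehyde, C=O
Why: Copper-catalysed conjugate addition (syn carbometalation) of the 4-silyloxy-2-ynoate puts the vinyl group on C7, aldol capture at C11 by formaldehyde adds C13 on the vinyl side (also the sterically preferred side of the allenolate), and acid removes the TES group so that the C6 hydroxyl, cis to the ester, lactonises; no stereocenter is formed.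

Step 6
Reactants: 9 (5R)-3-(hydroxymethyl)-5-[(1Z)-2-iodoprop-1-en-1-yl]-4-vinylfuran-2(5H)-one
Product: 10 (5R)-3-{[tert-butyl(diphenyl)silyl]oxymethyl}-5-[(1Z)-2-iodoprop-1-en-1-yl]-4-vinylfuran-2(5H)-one
Conditions: TBDPSCl, imidazole, DMF, 0 °C → rt
Reagents that add atoms: tert-butyldiphenylsilyl chloride, CC(C)(C)[Si](Cl)(c1ccccc1)c1ccccc1
Why: Silylation of the primary allylic alcohol gives a C13 ether robust enough to outlast the later removal of a triethylsilyl group.

Step 7
Reactants: 10 (5R)-3-{[tert-butyl(diphenyl)silyl]oxymethyl}-5-[(1Z)-2-iodoprop-1-en-1-yl]-4-vinylfuran-2(5H)-one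
Product: 12 (2R)-4-{[tert-butyl(diphenyl)silyl]oxymethyl}-2-[(1Z)-2-iodoprop-1-en-1-yl]-5-oxo-2,5-dihydrofuran-3-carbaldehyde, via diol 11 (not isolated)
Conditions: OsO4 (cat.), NaIO4, 2,6-lutidine, dioxane/H2O, rt
Reagents that add atoms: osmium tetroxide, O=[Os](=O)(=O)=O; sodium periodate, [Na+].[O-]I(=O)(=O)=O
Why: Lemieux–Johnson oxidation should cleave only the terminal vinyl group, the iodoalkene and the tetrasubstituted butenolide alkene being too electron-poor and hindered for OsO4, and so leaves C8 as the aldehyde.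

Step 8
Reactants: 13 (1-ethoxycyclopropoxy)trimethylsilane
Product: 14 1-ethoxycyclopropan-1-ol
Conditions: MeOH, rt
Reagents that add atoms: none
Why: Methanolysis of the silyl ketal gives the cyclopropanone ethyl hemiketal, the storable cyclopropanone equivalent.

Step 9
Reactants: 14 1-ethoxycyclopropan-1-ol; 15 2-bromoprop-2-en-1-ol
Product: 17 1-(3-hydroxyprop-1-en-2-yl)cyclopropan-1-ol, via cyclopropanone 16 (not isolated)
Conditions: 15, t-BuLi (3 equiv), Et2O, −78 → 0 °C; 14, MeMgBr (1 equiv), THF, 0 °C; combine, −78 °C → rt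
Reagents that add atoms: none
Why: Bromine–lithium exchange on the lithium alkoxide gives the 2-lithioallyl alkoxide (future C10), which adds to cyclopropanone released from the magnesium salt of the hemiketal to form the C10–C1 bond (organometallic addition to a cyclopropanone hemiketal).

Step 10
Reactants: 17 1-(3-hydroxyprop-1-en-2-yl)cyclopropan-1-ol
Product: 18 2-(1-hydroxycyclopropyl)prop-2-en-1-yl acetate
Conditions: Ac2O (1.05 equiv), pyridine, CH2Cl2, 0 °C
Reagents that add atoms: acetic anhydride, CC(=O)OC(C)=O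
Why: Without an acyl-transfer catalyst the primary allylic hydroxyl is acetylated far faster than the tertiary cyclopropanol.

Step 11
Reactants: 18 2-(1-hydroxycyclopropyl)prop-2-en-1-yl acetate
Product: 19 2-{1-[(triethylsilyl)oxy]cyclopropyl}prop-2-en-1-yl acetate
Conditions: TESCl, imidazole, DMAP (cat.), DMF, rt
Reagents that add atoms: triethylsilyl chloride, CC[Si](Cl)(CC)CC
Why: Silylation masks the cyclopropanol so that palladium in the next step cannot open it through an alkoxide.

Step 12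
Reactants: 19 2-{1-[(triethylsilyl)oxy]cyclopropyl}prop-2-en-1-yl acetate
Product: 20 triethyl{1-[3-(4,4,5,5-tetramethyl-1,3,2-dioxaborolan-2-yl)prop-1-en-2-yl]cyclopropoxy}silane
Conditions: B2pin2, Pd2(dba)3 (cat.), DMSO, 50 °C
Reagents that add atoms: bis(pinacolato)diboron, CC1(C)OB(OC1(C)C)B1OC(C)(C)C(C)(C)O1
Why: Palladium-catalysed borylation of the allylic acetate through a π-allyl complex (Miyaura-type allylic borylation) should give the allylboronate, and the symmetrical 2-substituted allyl unit leaves no regiochemical question.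

Step 13
Reactants: 12 (2R)-4-{[tert-butyl(diphenyl)silyl]oxymethyl}-2-[(1Z)-2-iodoprop-1-en-1-yl]-5-oxo-2,5-dihydrofuran-3-carbaldehyde; 20 triethyl{1-[3-(4,4,5,5-tetramethyl-1,3,2-dioxaborolan-2-yl)prop-1-en-2-yl]cyclopropoxy}silane
Product: 21 (5R)-3-{[tert-butyl(diphenyl)silyl]oxymethyl}-4-[(1S)-1-hydroxy-3-{1-[(triethylsilyl)oxy]cyclopropyl}but-3-en-1-yl]-5-[(1Z)-2-iodoprop-1-en-1-yl]furan-2(5H)-one
Conditions: (S)-TRIP (5–10 mol %), toluene, −30 °C
Reagents that add atoms: none
Why: Chiral phosphoric acid-catalysed allylboration through a closed six-membered transition state should deliver the allyl group to the Si face of the aldehyde under catalyst control and set C8 as S, with no cationic intermediate that could expand the silyloxycyclopropane.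

Step 14
Reactants: 21 (5R)-3-{[tert-butyl(diphenyl)silyl]oxymethyl}-4-[(1S)-1-hydroxy-3-{1-[(triethylsilyl)oxy]cyclopropyl}but-3-en-1-yl]-5-[(1Z)-2-iodoprop-1-en-1-yl]furan-2(5H)-one
Product: 22 (5R)-4-[(1S)-1-{[tert-butyl(dimethyl)silyl]oxy}-3-{1-[(triethylsilyl)oxy]cyclopropyl}but-3-en-1-yl]-3-{[tert-butyl(diphenyl)silyl]oxymethyl}-5-[(1Z)-2-iodoprop-1-en-1-yl]furan-2(5H)-one
Conditions: TBSOTf, 2,6-lutidine, CH2Cl2, −78 °C
Reagents that add atoms: tert-butyldimethylsilyl triflate, CC(C)(C)[Si](C)(C)OS(=O)(=O)C(F)(F)F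
Why: Silyl triflate with a hindered base protects the hindered secondary C8 hydroxyl as a non-ionisable ether.

Step 15
Reactants: 22 (5R)-4-[(1S)-1-{[tert-butyl(dimethyl)silyl]oxy}-3-{1-[(triethylsilyl)oxy]cyclopropyl}but-3-en-1-yl]-3-{[tert-butyl(diphenyl)silyl]oxymethyl}-5-[(1Z)-2-iodoprop-1-en-1-yl]furan-2(5H)-one
Product: 23 (5R)-4-[(1S)-1-{[tert-butyl(dimethyl)silyl]oxy}-3-(1-hydroxycyclopropyl)but-3-en-1-yl]-3-{[tert-butyl(diphenyl)silyl]oxymethyl}-5-[(1Z)-2-iodoprop-1-en-1-yl]furan-2(5H)-one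
Conditions: HF·pyridine, pyridine, THF, 0 °C
Reagents that add atoms: none
Why: Buffered fluoride should cleave the triethylsilyl ether well before the secondary TBS and primary TBDPS ethers, under conditions too mild to protonate the alkene and expand the ring.

Step 16
Reactants: 23 (5R)-4-[(1S)-1-{[tert-butyl(dimethyl)silyl]oxy}-3-(1-hydroxycyclopropyl)but-3-en-1-yl]-3-{[tert-butyl(diphenyl)silyl]oxymethyl}-5-[(1Z)-2-iodoprop-1-en-1-yl]furan-2(5H)-one
Product: 24 8α-(tert-butyldimethylsilyloxy)-13-(tert-butyldiphenylsilyloxy)-1-oxogermacra-4,7(11),10(14)-trien-6α,12-olide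
Conditions: Pd(OAc)2 (10 mol %), XPhos (20 mol %), Cs2CO3, toluene, 80 °C, syringe-pump addition of 23 to 1 mM
Reagents that add atoms: none
Why: Proposed new method: zerovalent palladium should add to the C4–I bond with retention, carbonate should exchange iodide for the cyclopropanolate oxygen, and strain-driven β-carbon elimination should give the C3-palladated homoenolate of the C1 ketone, which reductively eliminates to form C3–C4. The closest known reaction type is the palladium-catalysed ring-opening cross-coupling of cyclopropanols with aryl and alkenyl halides, which has not been used to close a medium ring. The ten-membered carbocycle closes by C(sp3)–C(sp2) reductive elimination from an eleven-membered palladacycle, so both chain ends are already on one metal before the bond forms. No stereocenter is formed; the 4Z geometry is carried over from the iodide and C6 and C8 are untouched. The step needs reductive elimination to outrun β-hydride loss from C2, Heck-type attack on the 10(14)-alkene, ring expansion of the 1-alkenylcyclopropanol and oligomerisation; the bulky electron-rich biaryl phosphine, fast alkoxide exchange under insoluble carbonate and slow addition to high dilution are meant to secure this, and because the cyclopropanol has a mirror plane, cleavage of C1–C2 or of C1–C3 leads to one and the same homoenolate. Silyl ethers in place of the allylic acetates keep palladium from ionising C8–O and C13–O.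

Step 17
Reactants: 24 8α-(tert-butyldimethylsilyloxy)-13-(tert-butyldiphenylsilyloxy)-1-oxogermacra-4,7(11),10(14)-trien-6α,12-olide
Product: 25 8α,13-dihydroxy-1-oxogermacra-4,7(11),10(14)-trien-6α,12-olide
Conditions: HF·pyridine, THF, 0 °C → rt
Reagents that add atoms: none
Why: Acidic fluoride removes both silyl ethers without exposing the exo-methylene ketone or the acidic C6–H to base.

Step 18
Reactants: 25 8α,13-dihydroxy-1-oxogermacra-4,7(11),10(14)-trien-6α,12-olide
Product: 26 8α,13-diacetoxy-1-oxogermacra-4,7(11),10(14)-trien-6α,12-olide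
Conditions: Ac2O, pyridine, DMAP (cat.), CH2Cl2, 0 °C
Reagents that add atoms: acetic anhydride, CC(=O)OC(C)=O
Why: Standard acylation converts the two free hydroxyls into the acetates of the target while the C1 oxygen is still a ketone and needs no protection.

Step 19
Reactants: 26 8α,13-diacetoxy-1-oxogermacra-4,7(11),10(14)-trien-6α,12-olide
Product: 27 8α,13-diacetoxy-1α-hydroxygermacra-4,7(11),10(14)-trien-6α,12-olide
Conditions: (R)-2-methyl-CBS-oxazaborolidine, catecholborane, toluene, −78 °C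
Reagents that add atoms: none
Why: Corey–Bakshi–Shibata reduction should be 1,2-selective at low temperature and, with the α-branched alkenyl carbon C10 as the large group and C2 as the small one, the (R)-catalyst should deliver hydride to give the 1S (1α) carbinol; acetates and the butenolide are not reduced under these conditions.

**Compound list**

1 | but-2-yn-1-ol | CC#CCO | starting material
2 | (Z)-3-iodobut-2-en-1-ol | OC/C=C(/C)I | intermediate
3 | (Z)-3-iodobut-2-enal | O=C/C=C(/C)I | intermediate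
4 | methyl propiolate | C#CC(=O)OC | starting material
5 | methyl (4R,5Z)-4-hydroxy-6-iodohept-5-en-2-ynoate | COC(=O)C#C[C@H](O)/C=C(/C)I | intermediate
6 | methyl (4R,5Z)-6-iodo-4-[(triethylsilyl)oxy]hept-5-en-2-ynoate | COC(=O)C#C[C@H](O[Si](CC)(CC)CC)/C=C(/C)I | intermediate
7 | methyl (2Z,4R,5Z)-2-(hydroxymethyl)-6-iodo-4-[(triethylsilyl)oxy]-3-vinylhepta-2,5-dienoate | COC(=O)/C(CO)=C(/C=C)[C@H](O[Si](CC)(CC)CC)/C=C(/C)I | intermediate (not isolated)
8 | methyl (2Z,4R,5Z)-4-hydroxy-2-(hydroxymethyl)-6-iodo-3-vinylhepta-2,5-dienoate | COC(=O)/C(CO)=C(/C=C)[C@H](O)/C=C(/C)I | intermediate (not isolated)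
9 | (5R)-3-(hydroxymethyl)-5-[(1Z)-2-iodoprop-1-en-1-yl]-4-vinylfuran-2(5H)-one | C=CC1=C(CO)C(=O)O[C@@H]1/C=C(/C)I | intermediate
10 | (5R)-3-{[tert-butyl(diphenyl)silyl]oxymethyl}-5-[(1Z)-2-iodoprop-1-en-1-yl]-4-vinylfuran-2(5H)-one | C=CC1=C(CO[Si](c2ccccc2)(c2ccccc2)C(C)(C)C)C(=O)O[C@@H]1/C=C(/C)I | intermediate
11 | (5R)-3-{[tert-butyl(diphenyl)silyl]oxymethyl}-4-(1,2-dihydroxyethyl)-5-[(1Z)-2-iodoprop-1-en-1-yl]furan-2(5H)-one, both carbinol epimers | OCC(O)C1=C(CO[Si](c2ccccc2)(c2ccccc2)C(C)(C)C)C(=O)O[C@@H]1/C=C(/C)I | intermediate (not isolated)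
12 | (2R)-4-{[tert-butyl(diphenyl)silyl]oxymethyl}-2-[(1Z)-2-iodoprop-1-en-1-yl]-5-oxo-2,5-dihydrofuran-3-carbaldehyde | O=CC1=C(CO[Si](c2ccccc2)(c2ccccc2)C(C)(C)C)C(=O)O[C@@H]1/C=C(/C)I | intermediate
13 | (1-ethoxycyclopropoxy)trimethylsilane | CCOC1(CC1)O[Si](C)(C)C | starting material
14 | 1-ethoxycyclopropan-1-ol | CCOC1(O)CC1 | intermediate
15 | 2-bromoprop-2-en-1-ol | OCC(Br)=C | starting material
16 | cyclopropanone | O=C1CC1 | intermediate (not isolated)
17 | 1-(3-hydroxyprop-1-en-2-yl)cyclopropan-1-ol | C=C(CO)C1(O)CC1 | intermediate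
18 | 2-(1-hydroxycyclopropyl)prop-2-en-1-yl acetate | C=C(COC(C)=O)C1(O)CC1 | intermediate
19 | 2-{1-[(triethylsilyl)oxy]cyclopropyl}prop-2-en-1-yl acetate | C=C(COC(C)=O)C1(O[Si](CC)(CC)CC)CC1 | intermediate
20 | triethyl{1-[3-(4,4,5,5-tetramethyl-1,3,2-dioxaborolan-2-yl)prop-1-en-2-yl]cyclopropoxy}silane | C=C(CB1OC(C)(C)C(C)(C)O1)C2(O[Si](CC)(CC)CC)CC2 | intermediate
21 | (5R)-3-{[tert-butyl(diphenyl)silyl]oxymethyl}-4-[(1S)-1-hydroxy-3-{1-[(triethylsilyl)oxy]cyclopropyl}but-3-en-1-yl]-5-[(1Z)-2-iodoprop-1-en-1-yl]furan-2(5H)-one | C=C(C1(O[Si](CC)(CC)CC)CC1)C[C@H](O)C2=C(CO[Si](c3ccccc3)(c3ccccc3)C(C)(C)C)C(=O)O[C@@H]2/C=C(/C)I | intermediate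
22 | (5R)-4-[(1S)-1-{[tert-butyl(dimethyl)silyl]oxy}-3-{1-[(triethylsilyl)oxy]cyclopropyl}but-3-en-1-yl]-3-{[tert-butyl(diphenyl)silyl]oxymethyl}-5-[(1Z)-2-iodoprop-1-en-1-yl]furan-2(5H)-one | C=C(C1(O[Si](CC)(CC)CC)CC1)C[C@H](O[Si](C)(C)C(C)(C)C)C2=C(CO[Si](c3ccccc3)(c3ccccc3)C(C)(C)C)C(=O)O[C@@H]2/C=C(/C)I | intermediate
23 | (5R)-4-[(1S)-1-{[tert-butyl(dimethyl)silyl]oxy}-3-(1-hydroxycyclopropyl)but-3-en-1-yl]-3-{[tert-butyl(diphenyl)silyl]oxymethyl}-5-[(1Z)-2-iodoprop-1-en-1-yl]furan-2(5H)-one | C=C(C1(O)CC1)C[C@H](O[Si](C)(C)C(C)(C)C)C2=C(CO[Si](c3ccccc3)(c3ccccc3)C(C)(C)C)C(=O)O[C@@H]2/C=C(/C)I | intermediate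
24 | 8α-(tert-butyldimethylsilyloxy)-13-(tert-butyldiphenylsilyloxy)-1-oxogermacra-4,7(11),10(14)-trien-6α,12-olide | C=C1C[C@H](O[Si](C)(C)C(C)(C)C)C2=C(CO[Si](c3ccccc3)(c3ccccc3)C(C)(C)C)C(=O)O[C@@H]2/C=C(/C)CCC1=O | intermediate
25 | 8α,13-dihydroxy-1-oxogermacra-4,7(11),10(14)-trien-6α,12-olide | C=C1C[C@H](O)C2=C(CO)C(=O)O[C@@H]2/C=C(/C)CCC1=O | intermediate
26 | 8α,13-diacetoxy-1-oxogermacra-4,7(11),10(14)-trien-6α,12-olide | C=C1C[C@H](OC(C)=O)C2=C(COC(C)=O)C(=O)O[C@@H]2/C=C(/C)CCC1=O | intermediate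
27 | 8α,13-diacetoxy-1α-hydroxygermacra-4,7(11),10(14)-trien-6α,12-olide | C=C1C[C@H](OC(C)=O)C2=C(COC(C)=O)C(=O)O[C@@H]2/C=C(/C)CC[C@@H]1O | target

**Step count and risks**

Total: 19 steps. Longest linear sequence: 14 steps (steps 1–7, then 13–19); the allylboronate 20 is made in 5 steps (8–12).

Steps most likely to fail:

1. Step 16 (Proposed new method). What may go wrong: β-hydride loss from the palladium homoenolate, carbopalladation of the 10(14)-alkene or ring expansion of the alkenylcyclopropanol, intermolecular coupling, and base-induced epimerisation at C6. The fallback uses known chemistry, makes C3–C4 intermolecularly and closes the ring at C1–C10; it sets out from aldehyde 12 and comes back at enone 24.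
   - Catalytic asymmetric chromium-mediated 2-bromoallylation of 12 with 2,3-dibromopropene (CrBr3, chiral sulfonamide ligand chosen for 8S, Mn, Cp2ZrCl2) would give the bromoallyl carbinol (5R)-4-[(1S)-3-bromo-1-hydroxybut-3-en-1-yl]-3-{[tert-butyl(diphenyl)silyl]oxymethyl}-5-[(1Z)-2-iodoprop-1-en-1-yl]furan-2(5H)-one F1.
   - TBSOTf and 2,6-lutidine would give its C8 silyl ether F2.
   - Hydroboration of allyl 4-methoxybenzyl ether with 9-BBN would give 9-[3-(4-methoxybenzyloxy)propyl]-9-borabicyclo[3.3.1]nonane F3.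
   - B-alkyl Suzuki–Miyaura coupling of F3 with the alkenyl iodide of F2 (Pd(dppf)Cl2, AsPh3, Cs2CO3, DMF/THF/H2O, rt) would spare the alkenyl bromide and form C3–C4 in the PMB ether F4.
   - DDQ would free the primary alcohol F5, and Dess–Martin periodinane would give the C1 aldehyde F6.
   - A Nozaki–Hiyama–Kishi reaction (CrCl2, NiCl2 cat., DMSO, high dilution) would close the ten-membered ring to the macrocyclic C1 allylic alcohol F7 as both C1 epimers.
   - Dess–Martin oxidation of F7 would give 24.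

2. Step 5. What may go wrong: incomplete aldol capture of the magnesium allenolate by formaldehyde, loss of alkene geometry at C7=C11 so that part of the material cannot lactonise, or 1,2-addition to the ester. The fallback replaces the aldol by an alkylation with a boron-bearing one-carbon electrophile; it sets out from silyl ether 6 and comes back at butenolide 9.
   - The divinylcuprate from vinylMgBr and CuBr·SMe2 would add to 6 at −78 °C, and the alkenylcopper would be alkylated with retention by ICH2Bpin (HMPA) to give the allylboronate methyl (2Z,4R,5Z)-6-iodo-2-[(4,4,5,5-tetramethyl-1,3,2-dioxaborolan-2-yl)methyl]-4-[(triethylsilyl)oxy]-3-vinylhepta-2,5-dienoate F8.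
   - Oxidation of the C–B bond with NaBO3·4H2O would give hydroxy ester 7, and 1 M HCl as in step 5 would give 9.

3. Step 13. What may go wrong: slow addition of the bulky 2-substituted allylboronate to the hindered, electron-poor aldehyde, or poor facial selectivity at C8 under the acid catalyst. The fallback sets C8 by reduction instead of by addition; it sets out from 12 and 20 and comes back at carbinol 21.
   - Uncatalysed allylboration (toluene, rt to 50 °C) would give the C8-epimeric carbinols (5R)-3-{[tert-butyl(diphenyl)silyl]oxymethyl}-4-[1-hydroxy-3-{1-[(triethylsilyl)oxy]cyclopropyl}but-3-en-1-yl]-5-[(1Z)-2-iodoprop-1-en-1-yl]furan-2(5H)-one F9.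
   - Dess–Martin periodinane would give the C8 ketone F10.
   - Corey–Bakshi–Shibata reduction ((R)-2-methyl-CBS-oxazaborolidine, catecholborane, −78 °C), with the butenolide carbon C7 as the large group, would give the 8S carbinol 21.

**Further compounds**

F1 | step 16 | (5R)-4-[(1S)-3-bromo-1-hydroxybut-3-en-1-yl]-3-{[tert-butyl(diphenyl)silyl]oxymethyl}-5-[(1Z)-2-iodoprop-1-en-1-yl]furan-2(5H)-one | C=C(Br)C[C@H](O)C1=C(CO[Si](c2ccccc2)(c2ccccc2)C(C)(C)C)C(=O)O[C@@H]1/C=C(/C)I
F2 | step 16 | (5R)-4-[(1S)-3-bromo-1-{[tert-butyl(dimethyl)silyl]oxy}but-3-en-1-yl]-3-{[tert-butyl(diphenyl)silyl]oxymethyl}-5-[(1Z)-2-iodoprop-1-en-1-yl]furan-2(5H)-one | C=C(Br)C[C@H](O[Si](C)(C)C(C)(C)C)C1=C(CO[Si](c2ccccc2)(c2ccccc2)C(C)(C)C)C(=O)O[C@@H]1/C=C(/C)I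
F3 | step 16 | 9-[3-(4-methoxybenzyloxy)propyl]-9-borabicyclo[3.3.1]nonane | COc1ccc(COCCCB2C3CCCC2CCC3)cc1
F4 | step 16 | (5R)-4-[(1S)-3-bromo-1-{[tert-butyl(dimethyl)silyl]oxy}but-3-en-1-yl]-3-{[tert-butyl(diphenyl)silyl]oxymethyl}-5-[(1Z)-5-(4-methoxybenzyloxy)-2-methylpent-1-en-1-yl]furan-2(5H)-one | C=C(Br)C[C@H](O[Si](C)(C)C(C)(C)C)C1=C(CO[Si](c2ccccc2)(c2ccccc2)C(C)(C)C)C(=O)O[C@@H]1/C=C(/C)CCCOCc3ccc(OC)cc3
F5 | step 16 | (5R)-4-[(1S)-3-bromo-1-{[tert-butyl(dimethyl)silyl]oxy}but-3-en-1-yl]-3-{[tert-butyl(diphenyl)silyl]oxymethyl}-5-[(1Z)-5-hydroxy-2-methylpent-1-en-1-yl]furan-2(5H)-one | C=C(Br)C[C@H](O[Si](C)(C)C(C)(C)C)C1=C(CO[Si](c2ccccc2)(c2ccccc2)C(C)(C)C)C(=O)O[C@@H]1/C=C(/C)CCCO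
F6 | step 16 | (4Z)-5-[(2R)-3-[(1S)-3-bromo-1-{[tert-butyl(dimethyl)silyl]oxy}but-3-en-1-yl]-4-{[tert-butyl(diphenyl)silyl]oxymethyl}-5-oxo-2,5-dihydrofuran-2-yl]-4-methylpent-4-enal | C=C(Br)C[C@H](O[Si](C)(C)C(C)(C)C)C1=C(CO[Si](c2ccccc2)(c2ccccc2)C(C)(C)C)C(=O)O[C@@H]1/C=C(/C)CCC=O
F7 | step 16 | 8α-(tert-butyldimethylsilyloxy)-13-(tert-butyldiphenylsilyloxy)-1-hydroxygermacra-4,7(11),10(14)-trien-6α,12-olide, both C1 epimers | C=C1C[C@H](O[Si](C)(C)C(C)(C)C)C2=C(CO[Si](c3ccccc3)(c3ccccc3)C(C)(C)C)C(=O)O[C@@H]2/C=C(/C)CCC1O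
F8 | step 5 | methyl (2Z,4R,5Z)-6-iodo-2-[(4,4,5,5-tetramethyl-1,3,2-dioxaborolan-2-yl)methyl]-4-[(triethylsilyl)oxy]-3-vinylhepta-2,5-dienoate | COC(=O)/C(CB1OC(C)(C)C(C)(C)O1)=C(/C=C)[C@H](O[Si](CC)(CC)CC)/C=C(/C)I
F9 | step 13 | (5R)-3-{[tert-butyl(diphenyl)silyl]oxymethyl}-4-[1-hydroxy-3-{1-[(triethylsilyl)oxy]cyclopropyl}but-3-en-1-yl]-5-[(1Z)-2-iodoprop-1-en-1-yl]furan-2(5H)-one, both C8 epimers | C=C(C1(O[Si](CC)(CC)CC)CC1)CC(O)C2=C(CO[Si](c3ccccc3)(c3ccccc3)C(C)(C)C)C(=O)O[C@@H]2/C=C(/C)I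
F10 | step 13 | (5R)-3-{[tert-butyl(diphenyl)silyl]oxymethyl}-5-[(1Z)-2-iodoprop-1-en-1-yl]-4-(3-{1-[(triethylsilyl)oxy]cyclopropyl}but-3-enoyl)furan-2(5H)-one | C=C(C1(O[Si](CC)(CC)CC)CC1)CC(=O)C2=C(CO[Si](c3ccccc3)(c3ccccc3)C(C)(C)C)C(=O)O[C@@H]2/C=C(/C)I
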